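**Retrosynthetic overview**

1. The target is read as the (3R,7R,10S,11R,14E,18R,22S)-10,11-oxide of tetramethylsqualene. Its only ring is a nerol-type oxirane (the two chain carbons are cis), made first by Sharpless epoxidation of nerol and carried through.
2. C12–C13 is made by alkylating the right-half allylic sulfone anion with the left-half epoxy triflate, followed by palladium-catalysed hydride desulfonylation.
3. Key disconnection: the four C–CH3 bonds at C3, C7, C18 and C22. Each is formed together with its exo-methylene by copper-catalysed enantioselective SN2′ methylation of an (E)-2-alkyl allylic chloride, a laboratory copy of the biosynthetic C-methylation. C3 and C7 are set in one flask; C22 and C18 are set one after the other with enantiomeric ligands.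
4. All allylic chlorides come from one hydroxylated homoprenyl phosphonoacetate (HWE) and two C6 aldehydes, obtained by ozonolysis of silylated nerol oxide and of geranyl phenyl sulfone.
5. Ring order: the oxirane (step 3) is the only ring formed.

Ligand: PA = N,N-bis[1-(2-methoxyphenyl)ethyl]dinaphtho[2,1-d:1′,2′-f][1,3,2]dioxaphosphepin-4-amine (binaphthol phosphoramidite). (S,S,S)-PA has the (S)-binaphthyl unit and two (S) amine carbons; (R,R,R)-PA is its enantiomer.

Assumption: (S,S,S)-PA delivers CH3 to the face that gives the R centre (priority C(=CH2) > CH2 > CH3 > H) and (R,R,R)-PA gives S; this is checked by correlation on the first SN2′ product, and the two ligand enantiomers are exchanged throughout if the sense is the reverse.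

**Route**

Step 1
Reactants: 1 triethyl phosphonoacetate; 2 5-bromo-2-methylpent-2-ene
Product: 4 ethyl 2-(diethoxyphosphoryl)-6-methylhept-5-enoate (racemic), via sodium phosphonoacetate carbanion 3 (not isolated)
Conditions: NaH (1.0 equiv), DMF, 0 °C; then 2 (0.7 equiv), 60 °C
Reagents that add atoms: sodium hydride, [Na+].[H-]
Why: SN2 C-alkylation of the stabilised phosphonate carbanion by a primary bromide (phosphonoacetate alkylation), with excess 1 to suppress dialkylation.

Step 2
Reactants: 4 ethyl 2-(diethoxyphosphoryl)-6-methylhept-5-enoate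
Product: 5 ethyl (5E)-2-(diethoxyphosphoryl)-7-hydroxy-6-methylhept-5-enoate
Conditions: SeO2 (0.3 equiv), tBuOOH (3 equiv), salicylic acid (0.1 equiv), CH2Cl2, 0 °C to rt
Reagents that add atoms: tert-butyl hydroperoxide, CC(C)(C)OO
Why: Catalytic SeO2 allylic oxidation (ene reaction then [2,3] shift, Sharpless–Umbreit conditions) attacks only the (E)-methyl group of the isopropylidene alkene and gives the (E)-allylic alcohol.

Step 3
Reactants: 6 nerol, (2Z)-3,7-dimethylocta-2,6-dien-1-ol
Product: 7 [(2R,3S)-3-methyl-3-(4-methylpent-3-en-1-yl)oxiran-2-yl]methanol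
Conditions: Ti(OiPr)4 (5 mol%), D-(−)-diethyl tartrate (6 mol%), tBuOOH (2 equiv), 4 Å molecular sieves, CH2Cl2, −20 °C
Reagents that add atoms: tert-butyl hydroperoxide, CC(C)(C)OO
Why: Sharpless asymmetric epoxidation touches only the allylic alcohol alkene, and with D-(−)-diethyl tartrate the (Z)-alcohol gives the (2R,3S)-oxirane, which fixes C10 (S), C11 (R) and the cis relation of the two chain carbons of the target.

Step 4
Reactants: 7 [(2R,3S)-3-methyl-3-(4-methylpent-3-en-1-yl)oxiran-2-yl]methanol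
Product: 8 tert-butyl(dimethyl){[(2R,3S)-3-methyl-3-(4-methylpent-3-en-1-yl)oxiran-2-yl]methoxy}silane
Conditions: TBSCl, imidazole, DMF, rt
Reagents that add atoms: tert-butyldimethylsilyl chloride, CC(C)(C)[Si](C)(C)Cl
Why: Standard silylation of the primary alcohol, which also blocks Payne rearrangement in the basic steps that follow.

Step 5
Reactants: 8 tert-butyl(dimethyl){[(2R,3S)-3-methyl-3-(4-methylpent-3-en-1-yl)oxiran-2-yl]methoxy}silane
Product: 10 3-[(2S,3R)-3-({[tert-butyl(dimethyl)silyl]oxy}methyl)-2-methyloxiran-2-yl]propanal, via secondary ozonide 9 (not isolated)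
Conditions: O3, CH2Cl2, −78 °C; then PPh3, −78 °C to rt
Reagents that add atoms: ozone, [O-][O+]=O
Why: Ozonolysis with reductive work-up cleaves the only C=C bond left and leaves the oxirane and silyl ether untouched.

Step 6
Reactants: 10 3-[(2S,3R)-3-({[tert-butyl(dimethyl)silyl]oxy}methyl)-2-methyloxiran-2-yl]propanal; 5 ethyl (5E)-2-(diethoxyphosphoryl)-7-hydroxy-6-methylhept-5-enoate
Product: 11 ethyl (2E)-5-[(2S,3R)-3-({[tert-butyl(dimethyl)silyl]oxy}methyl)-2-methyloxiran-2-yl]-2-[(3E)-5-hydroxy-4-methylpent-3-en-1-yl]pent-2-enoate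
Conditions: LiCl, DBU, MeCN, 0 °C to rt
Reagents that add atoms: none
Why: Horner–Wadsworth–Emmons olefination under Masamune–Roush conditions tolerates the free hydroxyl and the oxirane and gives mainly the (E)-enoate (ester trans to the aldehyde-derived chain); the minor Z isomer is removed by chromatography.

Step 7
Reactants: 11 ethyl (2E)-5-[(2S,3R)-3-({[tert-butyl(dimethyl)silyl]oxy}methyl)-2-methyloxiran-2-yl]-2-[(3E)-5-hydroxy-4-methylpent-3-en-1-yl]pent-2-enoate
Product: 12 (2E,6E)-9-[(2S,3R)-3-({[tert-butyl(dimethyl)silyl]oxy}methyl)-2-methyloxiran-2-yl]-6-(hydroxymethyl)-2-methylnona-2,6-dien-1-ol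
Conditions: iBu2AlH (3.5 equiv), CH2Cl2, −78 °C
Reagents that add atoms: none
Why: 1,2-Reduction of the enoate to the allylic alcohol by iBu2AlH at −78 °C, where the hindered silyloxymethyl oxirane is not opened.

Step 8
Reactants: 12 (2E,6E)-9-[(2S,3R)-3-({[tert-butyl(dimethyl)silyl]oxy}methyl)-2-methyloxiran-2-yl]-6-(hydroxymethyl)-2-methylnona-2,6-dien-1-ol
Product: 13 tert-butyl({(2R,3S)-3-[(3E,7E)-9-chloro-4-(chloromethyl)-8-methylnona-3,7-dien-1-yl]-3-methyloxiran-2-yl}methoxy)dimethylsilane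
Conditions: PPh3 (2.4 equiv), hexachloroacetone, CH2Cl2, −40 to 0 °C
Reagents that add atoms: hexachloroacetone, ClC(Cl)(Cl)C(=O)C(Cl)(Cl)Cl
Why: Appel-type chlorination (PPh3/hexachloroacetone) converts both primary allylic alcohols into chlorides under neutral conditions without allylic transposition or change of alkene geometry.

Step 9
Reactants: 13 tert-butyl({(2R,3S)-3-[(3E,7E)-9-chloro-4-(chloromethyl)-8-methylnona-3,7-dien-1-yl]-3-methyloxiran-2-yl}methoxy)dimethylsilane
Product: 14 tert-butyl(dimethyl)({(2R,3S)-3-methyl-3-[(3R,7R)-3,7,8-trimethyl-4-methylidenenon-8-en-1-yl]oxiran-2-yl}methoxy)silane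
Conditions: Cu(O2CC4H3S) (copper thiophene-2-carboxylate, 10 mol%), (S,S,S)-PA (11 mol%), MeMgBr (2.6 equiv in Et2O, added over 4 h), CH2Cl2, −78 °C
Reagents that add atoms: methylmagnesium bromide, C[Mg]Br
Why: Proposed new method: the closest known reaction type is copper/phosphoramidite asymmetric allylic alkylation of β-substituted allylic chlorides with alkyl Grignard reagents, stretched here to MeMgBr and to two sites in one flask; the monovalent copper–ligand complex adds at the γ carbon anti to chloride to give a trivalent copper σ-allyl species that reductively eliminates before it isomerises, so CH3 ends on C3 and C7 (SN2′), each CH2Cl carbon becomes an exo-methylene, and the ligand sets both remote centres independently as R (sense as assumed above).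

Step 10
Reactants: 14 tert-butyl(dimethyl)({(2R,3S)-3-methyl-3-[(3R,7R)-3,7,8-trimethyl-4-methylidenenon-8-en-1-yl]oxiran-2-yl}methoxy)silane
Product: 15 {(2R,3S)-3-methyl-3-[(3R,7R)-3,7,8-trimethyl-4-methylidenenon-8-en-1-yl]oxiran-2-yl}methanol (left half)
Conditions: Bu4NF, THF, 0 °C
Reagents that add atoms: none
Why: Fluoride desilylation frees the primary alcohol; the trisubstituted 2,3-epoxy alcohol is the favoured Payne isomer, so the oxirane stays in place.

Step 11
Reactants: 16 geranyl bromide, (2E)-1-bromo-3,7-dimethylocta-2,6-diene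
Product: 17 {[(2E)-3,7-dimethylocta-2,6-dien-1-yl]sulfonyl}benzene (geranyl phenyl sulfone)
Conditions: PhSO2Na, DMF, rt
Reagents that add atoms: sodium benzenesulfinate, [Na+].[O-]S(=O)c1ccccc1
Why: SN2 S-alkylation of the sulfinate at the primary allylic carbon keeps the (E)-alkene that becomes C14=C15.

Step 12
Reactants: 17 {[(2E)-3,7-dimethylocta-2,6-dien-1-yl]sulfonyl}benzene
Product: 19 (4E)-4-methyl-6-(phenylsulfonyl)hex-4-enal, via secondary ozonide 18 (not isolated)
Conditions: O3 (1.0 equiv), CH2Cl2–pyridine, −78 °C; then PPh3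
Reagents that add atoms: ozone, [O-][O+]=O
Why: Chemoselective ozonolysis: the allylic sulfonyl group makes the C2=C3 alkene electron-poor, so one equivalent of ozone cleaves the remote isopropylidene alkene first.

Step 13
Reactants: 19 (4E)-4-methyl-6-(phenylsulfonyl)hex-4-enal; 5 ethyl (5E)-2-(diethoxyphosphoryl)-7-hydroxy-6-methylhept-5-enoate
Product: 20 ethyl (2E,6E)-2-[(3E)-5-hydroxy-4-methylpent-3-en-1-yl]-6-methyl-8-(phenylsulfonyl)octa-2,6-dienoate
Conditions: LiCl, DBU, MeCN, 0 °C to rt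
Reagents that add atoms: none
Why: Horner–Wadsworth–Emmons olefination (Masamune–Roush); the amine base deprotonates only the lithium-chelated phosphonate and not the allylic sulfone, and the (E)-enoate is the main isomer.

Step 14
Reactants: 20 ethyl (2E,6E)-2-[(3E)-5-hydroxy-4-methylpent-3-en-1-yl]-6-methyl-8-(phenylsulfonyl)octa-2,6-dienoate
Product: 21 ethyl (2E,6E)-2-[(3E)-5-chloro-4-methylpent-3-en-1-yl]-6-methyl-8-(phenylsulfonyl)octa-2,6-dienoate
Conditions: PPh3, hexachloroacetone, CH2Cl2, −40 to 0 °C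
Reagents that add atoms: hexachloroacetone, ClC(Cl)(Cl)C(=O)C(Cl)(Cl)Cl
Why: Appel-type chlorination of the primary allylic alcohol without transposition; ester and sulfone are inert.

Step 15
Reactants: 21 ethyl (2E,6E)-2-[(3E)-5-chloro-4-methylpent-3-en-1-yl]-6-methyl-8-(phenylsulfonyl)octa-2,6-dienoate
Product: 22 ethyl (2E,6E)-2-[(3S)-3,4-dimethylpent-4-en-1-yl]-6-methyl-8-(phenylsulfonyl)octa-2,6-dienoate
Conditions: Cu(O2CC4H3S) (5 mol%), (R,R,R)-PA (5.5 mol%), MeMgBr (1.3 equiv, added over 3 h), CH2Cl2, −78 °C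
Reagents that add atoms: methylmagnesium bromide, C[Mg]Br
Why: Proposed new method: the same catalyst-controlled SN2′ methylation (closest known type: copper/phosphoramidite allylic alkylation of β-substituted allylic chlorides with Grignard reagents), here with the enantiomeric ligand so that the copper σ-allyl intermediate forms on the other alkene face and C22 is set as S, while the hindered enoate and the sulfone do not react with slowly added MeMgBr at −78 °C.

Step 16
Reactants: 22 ethyl (2E,6E)-2-[(3S)-3,4-dimethylpent-4-en-1-yl]-6-methyl-8-(phenylsulfonyl)octa-2,6-dienoate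
Product: 23 (2E,6E)-2-[(3S)-3,4-dimethylpent-4-en-1-yl]-6-methyl-8-(phenylsulfonyl)octa-2,6-dien-1-ol
Conditions: iBu2AlH (2.5 equiv), CH2Cl2, −78 °C
Reagents that add atoms: none
Why: 1,2-Reduction of the enoate to the (E)-2-substituted allylic alcohol; sulfone and isolated alkenes are untouched.

Step 17
Reactants: 23 (2E,6E)-2-[(3S)-3,4-dimethylpent-4-en-1-yl]-6-methyl-8-(phenylsulfonyl)octa-2,6-dien-1-ol
Product: 24 {[(2E,6E,10S)-7-(chloromethyl)-3,10,11-trimethyldodeca-2,6,11-trien-1-yl]sulfonyl}benzene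
Conditions: PPh3, hexachloroacetone, CH2Cl2, −40 to 0 °C
Reagents that add atoms: hexachloroacetone, ClC(Cl)(Cl)C(=O)C(Cl)(Cl)Cl
Why: Appel-type chlorination of the primary allylic alcohol with retention of position and geometry.

Step 18
Reactants: 24 {[(2E,6E,10S)-7-(chloromethyl)-3,10,11-trimethyldodeca-2,6,11-trien-1-yl]sulfonyl}benzene
Product: 25 {[(2E,6R,10S)-3,6,10,11-tetramethyl-7-methylidenedodeca-2,11-dien-1-yl]sulfonyl}benzene (right half)
Conditions: Cu(O2CC4H3S) (5 mol%), (S,S,S)-PA (5.5 mol%), MeMgBr (1.3 equiv, added over 3 h), CH2Cl2, −78 °C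
Reagents that add atoms: methylmagnesium bromide, C[Mg]Br
Why: Proposed new method: the same SN2′ methylation through a trivalent copper σ-allyl intermediate (closest known type: copper/phosphoramidite allylic alkylation of β-substituted allylic chlorides), now with (S,S,S)-PA so that C18 is set as R under catalyst control, the distant C22 centre having no influence.

Step 19
Reactants: 15 {(2R,3S)-3-methyl-3-[(3R,7R)-3,7,8-trimethyl-4-methylidenenon-8-en-1-yl]oxiran-2-yl}methanol; 25 {[(2E,6R,10S)-3,6,10,11-tetramethyl-7-methylidenedodeca-2,11-dien-1-yl]sulfonyl}benzene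
Product: 28 (2S,3R)-2-methyl-3-[(3E,7R,11S)-4,7,11,12-tetramethyl-8-methylidene-2-(phenylsulfonyl)trideca-3,12-dien-1-yl]-2-[(3R,7R)-3,7,8-trimethyl-4-methylidenenon-8-en-1-yl]oxirane (both epimers at the sulfonyl carbon), via epoxy triflate 26 (not isolated), via lithiated sulfone 27 (not isolated)
Conditions: 15: nBuLi, Et2O, −78 °C, then (CF3SO2)2O (1.0 equiv); 25: nBuLi, THF–DMPU, −78 °C; triflate solution added to the anion at −78 °C, then −40 °C
Reagents that add atoms: trifluoromethanesulfonic anhydride, O=S(=O)(OS(=O)(=O)C(F)(F)F)C(F)(F)F; n-butyllithium, [Li]CCCC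
Why: Sulfone alkylation (Julia-type C–C coupling): the α-sulfonyl allyl anion reacts at its α carbon with the primary triflate much faster than with the hindered trisubstituted oxirane, forming C12–C13 without touching any stereocentre.

Step 20
Reactants: 28 (2S,3R)-2-methyl-3-[(3E,7R,11S)-4,7,11,12-tetramethyl-8-methylidene-2-(phenylsulfonyl)trideca-3,12-dien-1-yl]-2-[(3R,7R)-3,7,8-trimethyl-4-methylidenenon-8-en-1-yl]oxirane
Product: 29 (2S,3R)-2-methyl-3-[(3E,7R,11S)-4,7,11,12-tetramethyl-8-methylidenetrideca-3,12-dien-1-yl]-2-[(3R,7R)-3,7,8-trimethyl-4-methylidenenon-8-en-1-yl]oxirane (CNP0329610.1)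
Conditions: PdCl2(Ph2PCH2CH2CH2PPh2) (5 mol%), LiBHEt3 (2.2 equiv), THF, −20 to 0 °C
Reagents that add atoms: none
Why: Palladium-catalysed reductive desulfonylation: zerovalent palladium ionises the allylic sulfone to a π-allyl complex and hydride is delivered to the less substituted terminus C13, which keeps the (E)-C14=C15 alkene, while the hindered oxirane is expected to survive at or below 0 °C.

**Compound list**

1 | triethyl phosphonoacetate | CCOC(=O)CP(=O)(OCC)OCC | starting material
2 | 5-bromo-2-methylpent-2-ene | CC(C)=CCCBr | starting material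
3 | sodium phosphonoacetate carbanion (sodium salt of 1) | [Na+].CCOC(=O)[CH-]P(=O)(OCC)OCC | intermediate
4 | ethyl 2-(diethoxyphosphoryl)-6-methylhept-5-enoate (racemic) | CCOC(=O)C(CCC=C(C)C)P(=O)(OCC)OCC | intermediate
5 | ethyl (5E)-2-(diethoxyphosphoryl)-7-hydroxy-6-methylhept-5-enoate (racemic at C2) | CCOC(=O)C(CC/C=C(\C)CO)P(=O)(OCC)OCC | intermediate
6 | nerol, (2Z)-3,7-dimethylocta-2,6-dien-1-ol | CC(C)=CCC/C(C)=C\CO | starting material
7 | [(2R,3S)-3-methyl-3-(4-methylpent-3-en-1-yl)oxiran-2-yl]methanol | CC(C)=CCC[C@]1(C)O[C@@H]1CO | intermediate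
8 | tert-butyl(dimethyl){[(2R,3S)-3-methyl-3-(4-methylpent-3-en-1-yl)oxiran-2-yl]methoxy}silane | CC(C)=CCC[C@]1(C)O[C@@H]1CO[Si](C)(C)C(C)(C)C | intermediate
9 | secondary ozonide of 8 (3,3-dimethyl-1,2,4-trioxolane carrying the oxiranylethyl chain at C5) | CC1(C)OOC(CC[C@]2(C)O[C@@H]2CO[Si](C)(C)C(C)(C)C)O1 | intermediate
10 | 3-[(2S,3R)-3-({[tert-butyl(dimethyl)silyl]oxy}methyl)-2-methyloxiran-2-yl]propanal | O=CCC[C@]1(C)O[C@@H]1CO[Si](C)(C)C(C)(C)C | intermediate
11 | ethyl (2E)-5-[(2S,3R)-3-({[tert-butyl(dimethyl)silyl]oxy}methyl)-2-methyloxiran-2-yl]-2-[(3E)-5-hydroxy-4-methylpent-3-en-1-yl]pent-2-enoate | CCOC(=O)/C(CC/C=C(\C)CO)=C/CC[C@]1(C)O[C@@H]1CO[Si](C)(C)C(C)(C)C | intermediate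
12 | (2E,6E)-9-[(2S,3R)-3-({[tert-butyl(dimethyl)silyl]oxy}methyl)-2-methyloxiran-2-yl]-6-(hydroxymethyl)-2-methylnona-2,6-dien-1-ol | OC/C(CC/C=C(\C)CO)=C/CC[C@]1(C)O[C@@H]1CO[Si](C)(C)C(C)(C)C | intermediate
13 | tert-butyl({(2R,3S)-3-[(3E,7E)-9-chloro-4-(chloromethyl)-8-methylnona-3,7-dien-1-yl]-3-methyloxiran-2-yl}methoxy)dimethylsilane | ClC/C(CC/C=C(\C)CCl)=C/CC[C@]1(C)O[C@@H]1CO[Si](C)(C)C(C)(C)C | intermediate
14 | tert-butyl(dimethyl)({(2R,3S)-3-methyl-3-[(3R,7R)-3,7,8-trimethyl-4-methylidenenon-8-en-1-yl]oxiran-2-yl}methoxy)silane | C=C(C)[C@H](C)CCC(=C)[C@H](C)CC[C@]1(C)O[C@@H]1CO[Si](C)(C)C(C)(C)C | intermediate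
15 | {(2R,3S)-3-methyl-3-[(3R,7R)-3,7,8-trimethyl-4-methylidenenon-8-en-1-yl]oxiran-2-yl}methanol (left half) | C=C(C)[C@H](C)CCC(=C)[C@H](C)CC[C@]1(C)O[C@@H]1CO | intermediate
16 | geranyl bromide, (2E)-1-bromo-3,7-dimethylocta-2,6-diene | CC(C)=CCC/C(C)=C/CBr | starting material
17 | {[(2E)-3,7-dimethylocta-2,6-dien-1-yl]sulfonyl}benzene | CC(C)=CCC/C(C)=C/CS(=O)(=O)c1ccccc1 | intermediate
18 | secondary ozonide of 17 (3,3-dimethyl-1,2,4-trioxolane carrying the sulfonyl alkenyl chain at C5) | CC1(C)OOC(CC/C(C)=C/CS(=O)(=O)c2ccccc2)O1 | intermediate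
19 | (4E)-4-methyl-6-(phenylsulfonyl)hex-4-enal | O=CCC/C(C)=C/CS(=O)(=O)c1ccccc1 | intermediate
20 | ethyl (2E,6E)-2-[(3E)-5-hydroxy-4-methylpent-3-en-1-yl]-6-methyl-8-(phenylsulfonyl)octa-2,6-dienoate | CCOC(=O)/C(CC/C=C(\C)CO)=C/CC/C(C)=C/CS(=O)(=O)c1ccccc1 | intermediate
21 | ethyl (2E,6E)-2-[(3E)-5-chloro-4-methylpent-3-en-1-yl]-6-methyl-8-(phenylsulfonyl)octa-2,6-dienoate | CCOC(=O)/C(CC/C=C(\C)CCl)=C/CC/C(C)=C/CS(=O)(=O)c1ccccc1 | intermediate
22 | ethyl (2E,6E)-2-[(3S)-3,4-dimethylpent-4-en-1-yl]-6-methyl-8-(phenylsulfonyl)octa-2,6-dienoate | CCOC(=O)/C(CC[C@H](C)C(=C)C)=C/CC/C(C)=C/CS(=O)(=O)c1ccccc1 | intermediate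
23 | (2E,6E)-2-[(3S)-3,4-dimethylpent-4-en-1-yl]-6-methyl-8-(phenylsulfonyl)octa-2,6-dien-1-ol | OC/C(CC[C@H](C)C(=C)C)=C/CC/C(C)=C/CS(=O)(=O)c1ccccc1 | intermediate
24 | {[(2E,6E,10S)-7-(chloromethyl)-3,10,11-trimethyldodeca-2,6,11-trien-1-yl]sulfonyl}benzene | ClC/C(CC[C@H](C)C(=C)C)=C/CC/C(C)=C/CS(=O)(=O)c1ccccc1 | intermediate
25 | {[(2E,6R,10S)-3,6,10,11-tetramethyl-7-methylidenedodeca-2,11-dien-1-yl]sulfonyl}benzene (right half) | O=S(=O)(C/C=C(\C)CC[C@@H](C)C(=C)CC[C@H](C)C(=C)C)c1ccccc1 | intermediate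
26 | {(2R,3S)-3-methyl-3-[(3R,7R)-3,7,8-trimethyl-4-methylidenenon-8-en-1-yl]oxiran-2-yl}methyl trifluoromethanesulfonate | C=C(C)[C@H](C)CCC(=C)[C@H](C)CC[C@]1(C)O[C@@H]1COS(=O)(=O)C(F)(F)F | intermediate
27 | α-lithio derivative of 25 (lithium at the sulfonyl-bearing carbon) | [Li]C(/C=C(\C)CC[C@@H](C)C(=C)CC[C@H](C)C(=C)C)S(=O)(=O)c1ccccc1 | intermediate
28 | (2S,3R)-2-methyl-3-[(3E,7R,11S)-4,7,11,12-tetramethyl-8-methylidene-2-(phenylsulfonyl)trideca-3,12-dien-1-yl]-2-[(3R,7R)-3,7,8-trimethyl-4-methylidenenon-8-en-1-yl]oxirane (epimers at the sulfonyl carbon) | C=C(C)[C@H](C)CCC(=C)[C@H](C)CC[C@]1(C)O[C@@H]1CC(/C=C(\C)CC[C@@H](C)C(=C)CC[C@H](C)C(=C)C)S(=O)(=O)c1ccccc1 | intermediate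
29 | (2S,3R)-2-methyl-3-[(3E,7R,11S)-4,7,11,12-tetramethyl-8-methylidenetrideca-3,12-dien-1-yl]-2-[(3R,7R)-3,7,8-trimethyl-4-methylidenenon-8-en-1-yl]oxirane | C=C(C)[C@H](C)CCC(=C)[C@H](C)CC[C@]1(C)O[C@@H]1CC/C=C(\C)CC[C@@H](C)C(=C)CC[C@H](C)C(=C)C | target

**Step count and risks**

Total step count: 20.
Longest linear sequence: 10 steps (6 to 29 through steps 3–10, 19 and 20; equally 16 to 29 through steps 11–20).

Three steps most likely to fail:

1. Step 9 (the same chemistry carries steps 15 and 18). MeMgBr on a β,γ-dialkyl allylic chloride may give SN2 product or low enantioselectivity, and two such events must both succeed; with four such centres in the target, even about 95:5 per event would leave hard-to-separate diastereomers. The fallback sets out from 12 and returns at 14, replacing catalyst control by Sharpless control with stereospecific steps. Both (E)-allylic alcohols of 12 are epoxidised with Ti(OiPr)4, L-(+)-diethyl tartrate and tBuOOH to the (2S,3S,6S,7S)-bis-epoxy diol F1. Me2CuLi then opens each new oxirane at its CH carbon with inversion, which places the methyl groups at C3 and C7 in the R configuration and gives the (2R,3R,6R,7R)-tetrol F2; the silyloxymethyl oxirane, which has no free hydroxyl to direct the cuprate, is expected to stay intact. Thiophosgene and DMAP convert the two primary/tertiary 1,2-diols into the bis(1,3-dioxolane-2-thione) F3. Corey–Winter elimination with 1,3-dimethyl-2-phenyl-1,3,2-diazaphospholidine at 40 °C turns each thiocarbonate into the exo-methylene and gives 14.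

2. Step 20. LiBHEt3 may open the oxirane before the palladium-catalysed reduction is complete. The fallback sets out from 15 and 27 (in place of steps 19 and 20) and returns at 29, forming the oxirane only after the hydride step. The lithium alkoxide of 15 (nBuLi, LiCl, THF) is combined with 27 and warmed to 0 °C. Under these aprotic Payne conditions the alkoxide equilibrates with the terminal oxirane (C11 inverted, C10 alkoxide), which 27 opens at C12 to give the (10S,11S)-diol sulfone F4. The dialkoxide tolerates PdCl2(Ph2PCH2CH2CH2PPh2)/LiBHEt3, giving the (10S,11S)-diol F5. MsCl in pyridine sulfonylates only the secondary C11 hydroxyl (mesylate F6), and K2CO3 in MeOH closes the oxirane with a second inversion at C11, giving 29.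

3. Step 12. Ozone may also cleave the C2=C3 alkene, and the yield depends on exact dosing. The fallback sets out from 17 and returns at 19 by epoxidation and glycol-type cleavage. mCPBA (1.0 equiv, CH2Cl2, 0 °C) epoxidises only the electron-rich isopropylidene alkene to the 6,7-epoxide F7, and H5IO6 in THF–water cleaves this oxirane to aldehyde 19.

**Further compounds**

F1 | step 9 | (2S,3S,6S,7S)-2,3:6,7-diepoxide of diol 12 (bis-epoxy diol) | OC[C@]1(C)O[C@H]1CC[C@@]2(CO)O[C@H]2CC[C@]3(C)O[C@@H]3CO[Si](C)(C)C(C)(C)C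
F2 | step 9 | (2R,3R,6R,7R)-9-[(2S,3R)-3-({[tert-butyl(dimethyl)silyl]oxy}methyl)-2-methyloxiran-2-yl]-6-(hydroxymethyl)-2,3,7-trimethylnonane-1,2,6-triol (tetrol) | OC[C@@](O)(C)[C@H](C)CC[C@](O)(CO)[C@H](C)CC[C@]1(C)O[C@@H]1CO[Si](C)(C)C(C)(C)C
F3 | step 9 | bis(1,3-dioxolane-2-thione) of tetrol F2 (cyclic thiocarbonates on both 1,2-diols) | S=C1OC[C@](C)(O1)[C@H](C)CC[C@]2(COC(=S)O2)[C@H](C)CC[C@]3(C)O[C@@H]3CO[Si](C)(C)C(C)(C)C
F4 | step 20 | (10S,11S)-10,11-diol bearing the phenylsulfonyl group at C13 (open-chain form of 28, target numbering) | C=C(C)[C@H](C)CCC(=C)[C@H](C)CC[C@](C)(O)[C@@H](O)CC(/C=C(\C)CC[C@@H](C)C(=C)CC[C@H](C)C(=C)C)S(=O)(=O)c1ccccc1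
F5 | step 20 | (3R,7R,10S,11S,14E,18R,22S)-2,3,7,10,15,18,22,23-octamethyl-6,19-dimethylidenetetracosa-1,14,23-triene-10,11-diol | C=C(C)[C@H](C)CCC(=C)[C@H](C)CC[C@](C)(O)[C@@H](O)CC/C=C(\C)CC[C@@H](C)C(=C)CC[C@H](C)C(=C)C
F6 | step 20 | 11-methanesulfonate of diol F5 (tertiary C10 hydroxyl free) | C=C(C)[C@H](C)CCC(=C)[C@H](C)CC[C@](C)(O)[C@@H](OS(C)(=O)=O)CC/C=C(\C)CC[C@@H](C)C(=C)CC[C@H](C)C(=C)C
F7 | step 12 | {[(2E)-5-(3,3-dimethyloxiran-2-yl)-3-methylpent-2-en-1-yl]sulfonyl}benzene (racemic 6,7-epoxide of 17) | CC1(C)OC1CC/C(C)=C/CS(=O)(=O)c2ccccc2
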